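**Retrosynthetic overview**
1. The butenolide is closed last by ring-closing metathesis of an allyl 2-alkylacrylate, which comes from the side-chain methyl ketone (enol triflate, carbonylation).
2. The C4 centre (CH3 and axial CO2Me) comes from α-face methylation of a C4 ester enolate; that ester comes from a geminal diester by dealkoxycarbonylation.
3. Key disconnection C9–C10 (ring B): the α-carbon of a ring A aldehyde is made electrophilic as an α-formyl radical (an enolonium equivalent) and closes 6-endo onto the nucleophilic (E)-trisubstituted alkene; oxidative termination leaves the C8 exocyclic methylene.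
4. Ring A comes from an enantioselective iminium/enamine Michael–aldol annulation of a malonate-tethered aldehyde with an (E)-enal; the C5 centre set there controls C10, C9 and C4.
5. The enal comes from (E)-geranylacetone by cross-metathesis with crotonaldehyde; ring order: A, then B, then the butenolide.

Assumption: (E)-geranylacetone is bought as the pure E isomer (the cheaper E/Z mixture would first be separated); C-locants in the text follow labdane numbering (C4 bears CH3/CO2Me, C5 and C10 are the ring-fusion carbons, C8 bears =CH2, C9 bears the side chain, C20 is the formyl carbon).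

**Step 1**
Reactants: 1 (5E)-6,10-dimethylundeca-5,9-dien-2-one ((E)-geranylacetone); 2 (2E)-but-2-enal (crotonaldehyde)
Product: 3 (2E,6E)-6-methyl-10-oxoundeca-2,6-dienal
Conditions: second-generation Hoveyda–Grubbs catalyst (3 mol%), 2 (5 equiv), CH2Cl2, 40 °C
Reagents that add atoms: none
Why: Olefin cross-metathesis, in which the ruthenium alkylidene engages the terminal isopropylidene (releasing volatile 2-methylbut-2-ene) much faster than the internal trisubstituted alkene flanked by two chains, and the new enal forms E under thermodynamic control; no stereocentre is made.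

**Step 2**
Reactants: 4 dimethyl propanedioate (dimethyl malonate); 5 prop-2-enal (acrolein)
Product: 6 dimethyl 2-(3-oxopropyl)propanedioate
Conditions: NaOMe (5 mol%), MeOH, 0 °C, 4 in threefold excess
Reagents that add atoms: none
Why: Base-catalysed Michael addition of the malonate to acrolein, with excess malonate suppressing double addition; no stereocentre is made.

**Step 3**
Reactants: 3 (2E,6E)-6-methyl-10-oxoundeca-2,6-dienal; 6 dimethyl 2-(3-oxopropyl)propanedioate
Product: 9 dimethyl (2R,3RS)-3-formyl-2-[(3E)-3-methyl-7-oxooct-3-en-1-yl]cyclohexane-1,1-dicarboxylate, via Michael adduct 7 (not isolated), via cyclohexenecarbaldehyde 8 (not isolated)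
Conditions: (S)-2-{bis[3,5-bis(trifluoromethyl)phenyl][(trimethylsilyl)oxy]methyl}pyrrolidine (10 mol%), PhCO2H (10 mol%), CH2Cl2, 23 °C; then diethyl 2,6-dimethyl-1,4-dihydropyridine-3,5-dicarboxylate (Hantzsch ester, 1.3 equiv), Bn2NH·CF3CO2H (20 mol%), 40 °C, same flask
Reagents that add atoms: none
Why: Iminium–enamine organocascade (Michael addition, intramolecular aldol condensation) followed by iminium-catalysed transfer hydrogenation, in which the (S)-diarylprolinol silyl ether shields one face of the (E)-iminium ion so the malonate carbon adds to C5 from the open face (2R, the H5-α series of the target), the C10 enamine formed in that event closes ring A on the tethered aldehyde and dehydrates, and the Hantzsch ester then reduces only the conjugated C=C; the C10 epimer mixture does not matter because C10 is planarised in step 4.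

**Step 4**
Reactants: 9 dimethyl (2R,3RS)-3-formyl-2-[(3E)-3-methyl-7-oxooct-3-en-1-yl]cyclohexane-1,1-dicarboxylate
Product: 10 dimethyl (4aS,5S,8aR)-4a-formyl-6-methylidene-5-(3-oxobutyl)octahydronaphthalene-1,1(2H)-dicarboxylate
Conditions: Mn(OAc)3·2H2O (2.2 equiv), Cu(OAc)2·H2O (0.5 equiv), degassed AcOH, 60 °C
Reagents that add atoms: none
Why: Proposed new method: trivalent manganese enolises and oxidises the α-branched aldehyde by one electron to a tertiary α-formyl radical (C10 made electrophilic, an enolonium equivalent), which adds 6-endo to the nucleophilic C9 of the (E)-alkene through a chair transition state with the C5 tether equatorial (trans ring fusion, CHO axial and anti to H5, C11 equatorial, so 4aS and 5S follow from C5), and divalent copper oxidises the tertiary C8 radical with loss of a methyl hydrogen to give mainly the exocyclic alkene; the closest known reactions are Mn(OAc)3/Cu(OAc)2 oxidative free-radical cyclizations of unsaturated β-dicarbonyl compounds and ketones and amine-catalysed SOMO cyclizations of aldehydes.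

**Step 5**
Reactants: 10 dimethyl (4aS,5S,8aR)-4a-formyl-6-methylidene-5-(3-oxobutyl)octahydronaphthalene-1,1(2H)-dicarboxylate
Product: 11 methyl (1RS,4aR,5S,8aS)-4a-formyl-6-methylidene-5-(3-oxobutyl)decahydronaphthalene-1-carboxylate
Conditions: LiCl (3 equiv), H2O (2 equiv), DMSO, 150 °C
Reagents that add atoms: none
Why: Krapcho dealkoxycarbonylation, in which chloride demethylates one geminal ester, the carboxylate loses CO2 and water protonates the enolate, while the non-enolisable aldehyde, the ketone and the alkene are inert under these neutral conditions; the C1 (labdane C4) mixture is reset in step 6 and the descriptors at 4a and 8a change only because of ligand priorities.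

**Step 6**
Reactants: 11 methyl (1RS,4aR,5S,8aS)-4a-formyl-6-methylidene-5-(3-oxobutyl)decahydronaphthalene-1-carboxylate
Product: 13 methyl (1S,4aS,5S,8aR)-4a-formyl-1-methyl-6-methylidene-5-{3-[(trimethylsilyl)oxy]but-3-en-1-yl}decahydronaphthalene-1-carboxylate, via silyl enol ether 12 (not isolated)
Conditions: Me3SiCl (1.1 equiv), LiN(iPr)2 (1.1 equiv, commercial solution), THF, −78 °C; then LiN(iPr)2 (1.5 equiv), −78 to −30 °C; MeI (3 equiv), −78 to −20 °C; cold aqueous NaHCO3 work-up
Reagents that add atoms: chlorotrimethylsilane C[Si](C)(C)Cl; iodomethane CI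
Why: Kinetic deprotonation of the methyl ketone under internal silyl quench masks it as the terminal silyl enol ether, the second portion of amide base forms the C4 ester enolate, and MeI alkylates it from the equatorial α-face because the β-face is blocked by the 1,3-diaxial C10 formyl group, giving the equatorial methyl and axial ester (1S); this is a substrate-controlled ester enolate alkylation in which the hindered, non-enolisable aldehyde is left alone at −78 °C.

**Step 7**
Reactants: 13 methyl (1S,4aS,5S,8aR)-4a-formyl-1-methyl-6-methylidene-5-{3-[(trimethylsilyl)oxy]but-3-en-1-yl}decahydronaphthalene-1-carboxylate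
Product: 14 methyl (1S,4aS,5S,8aR)-4a-formyl-1-methyl-6-methylidene-5-{3-[(trifluoromethanesulfonyl)oxy]but-3-en-1-yl}decahydronaphthalene-1-carboxylate
Conditions: PhNTf2 (1.2 equiv), CsF (2 equiv), DME, 23 °C
Reagents that add atoms: N-phenylbis(trifluoromethanesulfonimide) O=S(=O)(N(c1ccccc1)S(=O)(=O)C(F)(F)F)C(F)(F)F
Why: Fluoride desilylation releases the regiodefined cesium enolate in the presence of PhNTf2, which O-triflates it before it can equilibrate and without any strong base near the aldehyde; enol triflate formation from a silyl enol ether, no stereocentre touched.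

**Step 8**
Reactants: 14 methyl (1S,4aS,5S,8aR)-4a-formyl-1-methyl-6-methylidene-5-{3-[(trifluoromethanesulfonyl)oxy]but-3-en-1-yl}decahydronaphthalene-1-carboxylate; 15 prop-2-en-1-ol (allyl alcohol)
Product: 16 methyl (1S,4aS,5S,8aR)-4a-formyl-1-methyl-6-methylidene-5-{3-[(prop-2-en-1-yloxy)carbonyl]but-3-en-1-yl}decahydronaphthalene-1-carboxylate
Conditions: Pd(OAc)2 (5 mol%), PPh3 (10 mol%), CO (1 atm), Et3N (2 equiv), 15 (10 equiv), DMF, 50 °C
Reagents that add atoms: carbon monoxide [C-]#[O+]
Why: Palladium-catalysed alkoxycarbonylation of the enol triflate (oxidative addition, CO insertion, acyl transfer to allyl alcohol) gives the 2-substituted acrylate, with CO insertion outrunning any Heck reaction at the hindered exocyclic alkene; no stereocentre touched.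

**Step 9**
Reactants: 16 methyl (1S,4aS,5S,8aR)-4a-formyl-1-methyl-6-methylidene-5-{3-[(prop-2-en-1-yloxy)carbonyl]but-3-en-1-yl}decahydronaphthalene-1-carboxylate
Product: 17 methyl (1S,4aS,5S,8aR)-4a-formyl-1-methyl-6-methylidene-5-[2-(2-oxo-2,5-dihydrofuran-3-yl)ethyl]decahydronaphthalene-1-carboxylate (CNP0175906.1)
Conditions: second-generation Grubbs catalyst (5 mol%), 1,4-benzoquinone (10 mol%), toluene, 80 °C
Reagents that add atoms: none
Why: Ring-closing metathesis between the acrylate methylene and the allyl ester closes the five-membered α-substituted butenolide with loss of ethene, while the hindered 1,1-disubstituted C8 methylene does not engage and benzoquinone suppresses ruthenium hydride isomerisation; no stereocentre touched.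

**Compound list**
1 | (5E)-6,10-dimethylundeca-5,9-dien-2-one | CC(=O)CC/C=C(\C)CCC=C(C)C | starting material
2 | (2E)-but-2-enal | C/C=C/C=O | starting material
3 | (2E,6E)-6-methyl-10-oxoundeca-2,6-dienal | CC(=O)CC/C=C(\C)CC/C=C/C=O | intermediate
4 | dimethyl propanedioate | COC(=O)CC(=O)OC | starting material
5 | prop-2-enal | C=CC=O | starting material
6 | dimethyl 2-(3-oxopropyl)propanedioate | COC(=O)C(CCC=O)C(=O)OC | intermediate
7 | dimethyl 2-[(3R,6E)-6-methyl-1,10-dioxoundec-6-en-3-yl]-2-(3-oxopropyl)propanedioate | CC(=O)CC/C=C(\C)CC[C@H](CC=O)C(CCC=O)(C(=O)OC)C(=O)OC | intermediate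
8 | dimethyl (2R)-3-formyl-2-[(3E)-3-methyl-7-oxooct-3-en-1-yl]cyclohex-3-ene-1,1-dicarboxylate | CC(=O)CC/C=C(\C)CC[C@@H]1C(C=O)=CCCC1(C(=O)OC)C(=O)OC | intermediate
9 | dimethyl (2R,3RS)-3-formyl-2-[(3E)-3-methyl-7-oxooct-3-en-1-yl]cyclohexane-1,1-dicarboxylate | CC(=O)CC/C=C(\C)CC[C@@H]1C(C=O)CCCC1(C(=O)OC)C(=O)OC | intermediate
10 | dimethyl (4aS,5S,8aR)-4a-formyl-6-methylidene-5-(3-oxobutyl)octahydronaphthalene-1,1(2H)-dicarboxylate | C=C1CC[C@@H]2[C@](C=O)(CCCC2(C(=O)OC)C(=O)OC)[C@H]1CCC(C)=O | intermediate
11 | methyl (1RS,4aR,5S,8aS)-4a-formyl-6-methylidene-5-(3-oxobutyl)decahydronaphthalene-1-carboxylate | C=C1CC[C@@H]2[C@](C=O)(CCCC2C(=O)OC)[C@H]1CCC(C)=O | intermediate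
12 | methyl (1RS,4aR,5S,8aS)-4a-formyl-6-methylidene-5-{3-[(trimethylsilyl)oxy]but-3-en-1-yl}decahydronaphthalene-1-carboxylate | C=C1CC[C@@H]2[C@](C=O)(CCCC2C(=O)OC)[C@H]1CCC(=C)O[Si](C)(C)C | intermediate
13 | methyl (1S,4aS,5S,8aR)-4a-formyl-1-methyl-6-methylidene-5-{3-[(trimethylsilyl)oxy]but-3-en-1-yl}decahydronaphthalene-1-carboxylate | C=C1CC[C@@H]2[C@](C=O)(CCC[C@]2(C)C(=O)OC)[C@H]1CCC(=C)O[Si](C)(C)C | intermediate
14 | methyl (1S,4aS,5S,8aR)-4a-formyl-1-methyl-6-methylidene-5-{3-[(trifluoromethanesulfonyl)oxy]but-3-en-1-yl}decahydronaphthalene-1-carboxylate | C=C1CC[C@@H]2[C@](C=O)(CCC[C@]2(C)C(=O)OC)[C@H]1CCC(=C)OS(=O)(=O)C(F)(F)F | intermediate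
15 | prop-2-en-1-ol | C=CCO | starting material
16 | methyl (1S,4aS,5S,8aR)-4a-formyl-1-methyl-6-methylidene-5-{3-[(prop-2-en-1-yloxy)carbonyl]but-3-en-1-yl}decahydronaphthalene-1-carboxylate | C=C1CC[C@@H]2[C@](C=O)(CCC[C@]2(C)C(=O)OC)[C@H]1CCC(=C)C(=O)OCC=C | intermediate
17 | methyl (1S,4aS,5S,8aR)-4a-formyl-1-methyl-6-methylidene-5-[2-(2-oxo-2,5-dihydrofuran-3-yl)ethyl]decahydronaphthalene-1-carboxylate | C=C1CC[C@@H]2[C@](C=O)(CCC[C@]2(C)C(=O)OC)[C@H]1CCC1=CCOC1=O | target

**Step count and risks**
Total steps: 9. Longest linear sequence: 8 (steps 1 and 3 to 9, from 1); step 2 is a one-step side branch.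

The three steps most likely to fail:

Step 4 (key oxidative ring B closure). The risks are poor α-formyl radical generation from a simple aldehyde, competing oxidation at the methyl ketone, and endocyclic alkene isomers. The fallback sets out from 9 and comes back at 10. Amine-catalysed α-selenenylation of 9 with N-(phenylselanyl)phthalimide gives dimethyl (2S,3RS)-3-formyl-2-[(3E)-3-methyl-7-oxooct-3-en-1-yl]-3-(phenylselanyl)cyclohexane-1,1-dicarboxylate F3. Photolysis (hν, benzene, 25 °C) starts a phenylselanyl group-transfer radical chain in which the same α-formyl radical cyclises 6-endo and the C8 radical takes the PhSe group back, giving dimethyl (4aR,5R,6RS,8aR)-4a-formyl-6-methyl-5-(3-oxobutyl)-6-(phenylselanyl)octahydronaphthalene-1,1(2H)-dicarboxylate F4. Oxidation with H2O2/pyridine and syn-elimination of the selenoxide toward the methyl group gives 10.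

Step 3 (organocascade). The risks are that the aldol condensation closes in the wrong direction (the other aldehyde acting as the enamine partner) and that the one-pot reduction of the hindered enal is slow. The fallback sets out from 3 (with 4) and comes back at 9. The same (S)-diarylprolinol silyl ether/PhCO2H system adds plain dimethyl malonate 4 to 3 to give dimethyl 2-[(3R,6E)-6-methyl-1,10-dioxoundec-6-en-3-yl]propanedioate F1. K2CO3 and 1,3-diiodopropane in DMF alkylate the malonate carbon to give dimethyl 2-(3-iodopropyl)-2-[(3R,6E)-6-methyl-1,10-dioxoundec-6-en-3-yl]propanedioate F2. Pyrrolidine in MeCN (Stork enamine, 6-exo-tet C-alkylation at C10) followed by aqueous AcOH closes ring A and gives the saturated aldehyde 9 directly, so neither the aldol regiochemistry nor the transfer hydrogenation is needed.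

Step 6 (one-flask ketone masking and C4 methylation beside a free aldehyde). The risks are incomplete selectivity between ketone and ester deprotonation and aldol reaction of the ester enolate with the aldehyde. The fallback sets out from 11 and comes back at 14. Both carbonyl groups are masked with 1,2-bis(trimethylsilyloxy)ethane and catalytic Me3SiOTf (CH2Cl2, −78 to −20 °C) to give methyl (1RS,4aR,5S,8aS)-4a-(1,3-dioxolan-2-yl)-6-methylidene-5-[2-(2-methyl-1,3-dioxolan-2-yl)ethyl]decahydronaphthalene-1-carboxylate F5. LiN(iPr)2 then MeI (THF, −78 to −20 °C) gives methyl (1S,4aS,5S,8aR)-4a-(1,3-dioxolan-2-yl)-1-methyl-6-methylidene-5-[2-(2-methyl-1,3-dioxolan-2-yl)ethyl]decahydronaphthalene-1-carboxylate F6 with the same α-face selectivity. Aqueous HCl/THF releases methyl (1S,4aS,5S,8aR)-4a-formyl-1-methyl-6-methylidene-5-(3-oxobutyl)decahydronaphthalene-1-carboxylate F7. KN(SiMe3)2 with PhNTf2 at −78 °C converts the methyl ketone into the kinetic enol triflate 14, where the route resumes.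

**Further compounds**
F1 | step 3 | dimethyl 2-[(3R,6E)-6-methyl-1,10-dioxoundec-6-en-3-yl]propanedioate | CC(=O)CC/C=C(\C)CC[C@H](CC=O)C(C(=O)OC)C(=O)OC
F2 | step 3 | dimethyl 2-(3-iodopropyl)-2-[(3R,6E)-6-methyl-1,10-dioxoundec-6-en-3-yl]propanedioate | CC(=O)CC/C=C(\C)CC[C@H](CC=O)C(CCCI)(C(=O)OC)C(=O)OC
F3 | step 4 | dimethyl (2S,3RS)-3-formyl-2-[(3E)-3-methyl-7-oxooct-3-en-1-yl]-3-(phenylselanyl)cyclohexane-1,1-dicarboxylate | CC(=O)CC/C=C(\C)CC[C@@H]1C(C=O)([Se]c2ccccc2)CCCC1(C(=O)OC)C(=O)OC
F4 | step 4 | dimethyl (4aR,5R,6RS,8aR)-4a-formyl-6-methyl-5-(3-oxobutyl)-6-(phenylselanyl)octahydronaphthalene-1,1(2H)-dicarboxylate | CC1([Se]c2ccccc2)CC[C@@H]2[C@](C=O)(CCCC2(C(=O)OC)C(=O)OC)[C@H]1CCC(C)=O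
F5 | step 6 | methyl (1RS,4aR,5S,8aS)-4a-(1,3-dioxolan-2-yl)-6-methylidene-5-[2-(2-methyl-1,3-dioxolan-2-yl)ethyl]decahydronaphthalene-1-carboxylate | C=C1CC[C@@H]2[C@](C3OCCO3)(CCCC2C(=O)OC)[C@H]1CCC1(C)OCCO1
F6 | step 6 | methyl (1S,4aS,5S,8aR)-4a-(1,3-dioxolan-2-yl)-1-methyl-6-methylidene-5-[2-(2-methyl-1,3-dioxolan-2-yl)ethyl]decahydronaphthalene-1-carboxylate | C=C1CC[C@@H]2[C@](C3OCCO3)(CCC[C@]2(C)C(=O)OC)[C@H]1CCC1(C)OCCO1
F7 | step 6 | methyl (1S,4aS,5S,8aR)-4a-formyl-1-methyl-6-methylidene-5-(3-oxobutyl)decahydronaphthalene-1-carboxylate | C=C1CC[C@@H]2[C@](C=O)(CCC[C@]2(C)C(=O)OC)[C@H]1CCC(C)=O
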